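## Retrosynthetic overview

1. Ring A (the 1,2-dioxane) is closed last, by intramolecular oxa-Michael addition of a C6 tertiary hydroperoxide onto butenolide ring B; the cis ring fusion sets C3 from C4. Numbering: C1 lactone C=O, C2, C3 (CH–OO), C4 (C(Me)–O), C5 (CH2), C6 (C(Me)(chain)–OO); target = 3R,4R,6S.
2. The hydroperoxide comes from cobalt-catalysed hydroperoxysilylation of a 1,1-disubstituted alkene at C6.
3. Ring B is formed first, by Z-selective olefination of an α-silyloxy aldehyde and lactonisation onto the C4 tertiary alcohol.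
4. The C6 alkene comes from methylenation of a ketone, made by coupling a 10-phenyldecylzinc reagent with the acid chloride of acetonide-protected citramalic acid.
5. C4 is set first, by hydratase (hydro-lyase) catalysed enantioselective addition of water to achiral citraconic acid, giving (R)-citramalic acid.

Assumption: the cobalt step is taken as unselective at C6, so 20 and 21 are carried as about 1:1 C6-epimer mixtures (SMILES without a descriptor at that carbon; the 2′S epimer is the productive one) and 22 is separated from its C6 epimer after step 15.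

## Route

Step 1
Reactants: 1 1-bromo-4-phenylbutane; 2 1-bromo-6-chlorohexane
Product: 4 1-chloro-10-phenyldecane, via 4-phenylbutylmagnesium bromide 3 (not isolated)
Conditions: 1, Mg, THF, 40 °C; then 2, Li2CuCl4 (2 mol%), THF, 0 °C → rt
Reagents that add atoms: none
Why: Kochi-type copper-catalysed sp3–sp3 Grignard cross-coupling reacts at the C–Br bond of 2 only, leaving the chloride as the handle for the next organometallic.

Step 2
Reactants: 5 citraconic acid [(Z)-2-methylbut-2-enedioic acid]
Product: 6 (R)-citramalic acid [(2R)-2-hydroxy-2-methylbutanedioic acid]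
Conditions: maleate hydratase (hydro-lyase; cell-free extract of Pseudomonas pseudoalcaligenes), NaOH to pH 8, aq. phosphate buffer, 30 °C; then HCl, EtOAc extraction
Reagents that add atoms: water, O
Why: Enzymatic asymmetric hydration (hydratase, a hydro-lyase): the enzyme binds the Z-diacid in one orientation and delivers OH to one face of the methyl-bearing carbon, so the tertiary carbinol that becomes C4 is set as R in high ee.

Step 3
Reactants: 6 (R)-citramalic acid
Product: 7 2-[(4R)-2,2,4-trimethyl-5-oxo-1,3-dioxolan-4-yl]acetic acid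
Conditions: Me2C(OMe)2, p-TsOH·H2O (cat.), acetone, rt
Reagents that add atoms: 2,2-dimethoxypropane, COC(C)(C)OC
Why: Acid-catalysed transacetalisation closes the favoured five-membered dioxolanone on the α-hydroxy acid, masking the tertiary OH and its carboxyl and leaving only the CH2CO2H arm free, without touching the stereocentre.

Step 4
Reactants: 7 2-[(4R)-2,2,4-trimethyl-5-oxo-1,3-dioxolan-4-yl]acetic acid
Product: 8 2-[(4R)-2,2,4-trimethyl-5-oxo-1,3-dioxolan-4-yl]acetyl chloride
Conditions: (COCl)2, DMF (cat.), CH2Cl2, 0 °C → rt; evaporate, use crude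
Reagents that add atoms: oxalyl chloride, ClC(=O)C(=O)Cl
Why: Acid chloride formation through the Vilsmeier-type chloroiminium is neutral enough for the acetal-lactone to survive.

Step 5
Reactants: 4 1-chloro-10-phenyldecane; 8 2-[(4R)-2,2,4-trimethyl-5-oxo-1,3-dioxolan-4-yl]acetyl chloride
Product: 11 (5R)-2,2,5-trimethyl-5-(2-oxo-12-phenyldodecyl)-1,3-dioxolan-4-one, via 10-phenyldecylmagnesium chloride 9 (not isolated), via 10-phenyldecylzinc chloride 10 (not isolated)
Conditions: 4, Mg, THF, reflux; ZnCl2, THF, 0 °C; then 8, Pd(PPh3)4 (5 mol%), THF, 0 °C → rt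
Reagents that add atoms: none
Why: Negishi acylation (palladium-catalysed coupling of an alkylzinc with an acid chloride) stops cleanly at the ketone, and the mild organozinc does not attack the dioxolanone carbonyl.

Step 6
Reactants: 11 (5R)-2,2,5-trimethyl-5-(2-oxo-12-phenyldodecyl)-1,3-dioxolan-4-one
Product: 12 (5R)-2,2,5-trimethyl-5-(2-methylidene-12-phenyldodecyl)-1,3-dioxolan-4-one
Conditions: Zn, CH2Br2, TiCl4, THF (reagent pre-formed, −40 → 5 °C); then 11, CH2Cl2, rt
Reagents that add atoms: dibromomethane, BrCBr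
Why: Takai–Lombardo methylenation uses a non-basic titanium–zinc methylene reagent, so the ketone becomes the 1,1-disubstituted alkene without enolisation, the β-oxygen is not eliminated and the lactone carbonyl is left alone.

Step 7
Reactants: 12 (5R)-2,2,5-trimethyl-5-(2-methylidene-12-phenyldodecyl)-1,3-dioxolan-4-one
Product: 13 methyl (2R)-2-hydroxy-2-methyl-4-methylidene-14-phenyltetradecanoate
Conditions: K2CO3 (cat.), MeOH, 0 °C → rt
Reagents that add atoms: methanol, CO
Why: Base-catalysed methanolysis (transesterification) opens the dioxolanone to the methyl ester and releases acetone; with the ketone already gone, neither retro-aldol cleavage nor β-elimination is possible.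

Step 8
Reactants: 13 methyl (2R)-2-hydroxy-2-methyl-4-methylidene-14-phenyltetradecanoate
Product: 14 methyl (2R)-2-methyl-4-methylidene-14-phenyl-2-(triethylsilyloxy)tetradecanoate
Conditions: Et3SiOTf, 2,6-lutidine, CH2Cl2, 0 °C → rt
Reagents that add atoms: triethylsilyl trifluoromethanesulfonate, CC[Si](CC)(CC)OS(=O)(=O)C(F)(F)F
Why: Silylation with the reactive silyl triflate protects the hindered tertiary alcohol against the hydride, the oxidant and the phosphonate anion of the next three steps.

Step 9
Reactants: 14 methyl (2R)-2-methyl-4-methylidene-14-phenyl-2-(triethylsilyloxy)tetradecanoate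
Product: 15 (2R)-2-methyl-4-methylidene-14-phenyl-2-(triethylsilyloxy)tetradecan-1-ol
Conditions: i-Bu2AlH (2.5 equiv), CH2Cl2, −78 → 0 °C; aq. potassium sodium tartrate
Reagents that add atoms: none
Why: Aluminium hydride reduction of the ester is taken deliberately to the alcohol so that no over-reduction control is needed; the alkene and the silyl ether are inert.

Step 10
Reactants: 15 (2R)-2-methyl-4-methylidene-14-phenyl-2-(triethylsilyloxy)tetradecan-1-ol
Product: 16 (2R)-2-methyl-4-methylidene-14-phenyl-2-(triethylsilyloxy)tetradecanal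
Conditions: Dess–Martin periodinane, CH2Cl2, 0 °C → rt
Reagents that add atoms: none
Why: Dess–Martin oxidation gives the aldehyde under near-neutral conditions, and the quaternary α-carbon cannot epimerise.

Step 11
Reactants: 16 (2R)-2-methyl-4-methylidene-14-phenyl-2-(triethylsilyloxy)tetradecanal
Product: 17 methyl (2Z,4R)-4-methyl-6-methylidene-16-phenyl-4-(triethylsilyloxy)hexadec-2-enoate
Conditions: (CF3CH2O)2P(O)CH2CO2Me, KN(SiMe3)2, 18-crown-6, THF, −78 °C
Reagents that add atoms: methyl bis(2,2,2-trifluoroethyl)phosphonoacetate, COC(=O)CP(=O)(OCC(F)(F)F)OCC(F)(F)F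
Why: The Still–Gennari variant of the Horner–Wadsworth–Emmons reaction eliminates fast from the kinetic adduct and so gives the (Z)-enoate that ring B needs.

Step 12
Reactants: 17 methyl (2Z,4R)-4-methyl-6-methylidene-16-phenyl-4-(triethylsilyloxy)hexadec-2-enoate
Product: 19 (5R)-5-methyl-5-(2-methylidene-12-phenyldodecyl)furan-2(5H)-one, via Z-hydroxy enoate 18 (not isolated)
Conditions: p-TsOH·H2O (0.2 equiv), MeOH, rt
Reagents that add atoms: none
Why: Acid-catalysed desilylation frees the tertiary alcohol, which the Z-alkene holds next to the ester, so lactonisation (intramolecular transesterification) closes ring B.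

Step 13
Reactants: 19 (5R)-5-methyl-5-(2-methylidene-12-phenyldodecyl)furan-2(5H)-one
Product: 20 (5R)-5-methyl-5-[2-methyl-12-phenyl-2-(triethylsilylperoxy)dodecyl]furan-2(5H)-one (about 1:1 epimers at C2′)
Conditions: Co(thd)2 (10 mol%; thd = 2,2,6,6-tetramethylheptane-3,5-dionate), Et3SiH (2 equiv), O2 (1 atm), ClCH2CH2Cl, rt
Reagents that add atoms: dioxygen, O=O; triethylsilane, CC[SiH](CC)CC
Why: In the Mukaiyama–Isayama hydroperoxysilylation a cobalt hydride transfers a hydrogen atom to the electron-rich 1,1-disubstituted alkene, the tertiary radical traps O2 and is silylated, while the electron-poor butenolide alkene is left alone; the new peroxide-bearing centre (C6) forms without facial control.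

Step 14
Reactants: 20 (5R)-5-methyl-5-[2-methyl-12-phenyl-2-(triethylsilylperoxy)dodecyl]furan-2(5H)-one
Product: 21 (5R)-5-(2-hydroperoxy-2-methyl-12-phenyldodecyl)-5-methylfuran-2(5H)-one (about 1:1 epimers at C2′)
Conditions: HCl (cat.), MeOH, 0 °C
Reagents that add atoms: none
Why: Acid-catalysed methanolysis of the labile Si–O(O) bond frees the tertiary hydroperoxide without touching the butenolide.

Step 15
Reactants: 21 (5R)-5-(2-hydroperoxy-2-methyl-12-phenyldodecyl)-5-methylfuran-2(5H)-one
Product: 22 (3S,4aR,7aR)-3,4a-dimethyl-3-(10-phenyldecyl)hexahydrofuro[3,2-c][1,2]dioxin-6-one (target; 3R,4R,6S in the C1–C6 numbering)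
Conditions: Et2NH (0.5 equiv), CF3CH2OH, rt; SiO2 chromatography
Reagents that add atoms: none
Why: In this base-catalysed 6-exo-trig intramolecular oxa-Michael addition the tether from C4 can only reach the same face of ring B, so the bicycle is cis-fused and C3 is set as R by C4; the 2′S epimer of 21 gives 22, which is separated by chromatography from the C6 epimer formed from the 2′R epimer.

## Compound list

1 | 1-bromo-4-phenylbutane | BrCCCCc1ccccc1 | starting material
2 | 1-bromo-6-chlorohexane | ClCCCCCCBr | starting material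
3 | 4-phenylbutylmagnesium bromide (not isolated) | Br[Mg]CCCCc1ccccc1 | intermediate
4 | 1-chloro-10-phenyldecane | ClCCCCCCCCCCc1ccccc1 | intermediate
5 | citraconic acid, (Z)-2-methylbut-2-enedioic acid | C/C(C(=O)O)=C/C(=O)O | starting material
6 | (R)-citramalic acid, (2R)-2-hydroxy-2-methylbutanedioic acid | OC(=O)C[C@@](C(=O)O)(C)O | intermediate
7 | 2-[(4R)-2,2,4-trimethyl-5-oxo-1,3-dioxolan-4-yl]acetic acid | OC(=O)C[C@@]1(C)OC(C)(C)OC1=O | intermediate
8 | 2-[(4R)-2,2,4-trimethyl-5-oxo-1,3-dioxolan-4-yl]acetyl chloride | ClC(=O)C[C@@]1(C)OC(C)(C)OC1=O | intermediate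
9 | 10-phenyldecylmagnesium chloride (not isolated) | Cl[Mg]CCCCCCCCCCc1ccccc1 | intermediate
10 | 10-phenyldecylzinc chloride (not isolated) | Cl[Zn]CCCCCCCCCCc1ccccc1 | intermediate
11 | (5R)-2,2,5-trimethyl-5-(2-oxo-12-phenyldodecyl)-1,3-dioxolan-4-one | O=C(CCCCCCCCCCc1ccccc1)C[C@@]2(C)OC(C)(C)OC2=O | intermediate
12 | (5R)-2,2,5-trimethyl-5-(2-methylidene-12-phenyldodecyl)-1,3-dioxolan-4-one | C=C(CCCCCCCCCCc1ccccc1)C[C@@]2(C)OC(C)(C)OC2=O | intermediate
13 | methyl (2R)-2-hydroxy-2-methyl-4-methylidene-14-phenyltetradecanoate | C=C(CCCCCCCCCCc1ccccc1)C[C@@](C(=O)OC)(C)O | intermediate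
14 | methyl (2R)-2-methyl-4-methylidene-14-phenyl-2-(triethylsilyloxy)tetradecanoate | C=C(CCCCCCCCCCc1ccccc1)C[C@@](C(=O)OC)(C)O[Si](CC)(CC)CC | intermediate
15 | (2R)-2-methyl-4-methylidene-14-phenyl-2-(triethylsilyloxy)tetradecan-1-ol | C=C(CCCCCCCCCCc1ccccc1)C[C@@](CO)(C)O[Si](CC)(CC)CC | intermediate
16 | (2R)-2-methyl-4-methylidene-14-phenyl-2-(triethylsilyloxy)tetradecanal | C=C(CCCCCCCCCCc1ccccc1)C[C@@](C=O)(C)O[Si](CC)(CC)CC | intermediate
17 | methyl (2Z,4R)-4-methyl-6-methylidene-16-phenyl-4-(triethylsilyloxy)hexadec-2-enoate | C=C(CCCCCCCCCCc1ccccc1)C[C@@](/C=C\C(=O)OC)(C)O[Si](CC)(CC)CC | intermediate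
18 | methyl (2Z,4R)-4-hydroxy-4-methyl-6-methylidene-16-phenylhexadec-2-enoate (not isolated) | C=C(CCCCCCCCCCc1ccccc1)C[C@@](/C=C\C(=O)OC)(C)O | intermediate
19 | (5R)-5-methyl-5-(2-methylidene-12-phenyldodecyl)furan-2(5H)-one | C=C(CCCCCCCCCCc1ccccc1)C[C@@]2(C)OC(=O)C=C2 | intermediate
20 | (5R)-5-methyl-5-[2-methyl-12-phenyl-2-(triethylsilylperoxy)dodecyl]furan-2(5H)-one, about 1:1 epimers at C2′ | CC[Si](CC)(CC)OOC(C)(CCCCCCCCCCc1ccccc1)C[C@@]2(C)OC(=O)C=C2 | intermediate
21 | (5R)-5-(2-hydroperoxy-2-methyl-12-phenyldodecyl)-5-methylfuran-2(5H)-one, about 1:1 epimers at C2′ | OOC(C)(CCCCCCCCCCc1ccccc1)C[C@@]2(C)OC(=O)C=C2 | intermediate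
22 | (3S,4aR,7aR)-3,4a-dimethyl-3-(10-phenyldecyl)hexahydrofuro[3,2-c][1,2]dioxin-6-one | C[C@]1(CCCCCCCCCCc2ccccc2)C[C@@]2(C)OC(=O)C[C@H]2OO1 | target

## Step count and risks

Total step count: 15. Longest linear sequence: 14 steps (5 → 22, steps 2–15); step 1 is a one-step side branch.

Steps most likely to fail:

Step 6, methylenation of the β-oxygenated ketone. The risk is incomplete conversion or loss of the β-oxygen. The fallback is a two-stage Peterson olefination that sets out from 11 and comes back at 12. Me3SiCH2MgCl with CeCl3 (THF, −78 °C) adds to the ketone without enolising it and gives (5R)-5-{2-hydroxy-12-phenyl-2-[(trimethylsilyl)methyl]dodecyl}-2,2,5-trimethyl-1,3-dioxolan-4-one F1 (a mixture at the carbinol carbon, which does not matter). BF3·OEt2 (CH2Cl2, 0 °C) then triggers anti-elimination to 12.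

Step 13, cobalt hydroperoxysilylation. The risk is reduction or hydration instead of silyl peroxide formation, or attack on ring B. The fallback replaces radical by ionic C–O bond formation, sets out from 19 and comes back at 21, bypassing 20. Dry HBr (CH2Cl2, −40 °C, dark) adds in the Markovnikov sense to give (5R)-5-(2-bromo-2-methyl-12-phenyldodecyl)-5-methylfuran-2(5H)-one F2. AgOCOCF3 with anhydrous H2O2 in Et2O (0 °C) then replaces bromide by OOH through the tertiary cation and gives 21 as the same epimer mixture.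

Step 15, ring closure. The risks are retro-Michael reaction, Kornblum–DeLaMare cleavage at C3–H and sluggish addition of the tertiary hydroperoxide. The fallback closes ring A on an open-chain (E)-enoate and forms ring B last; it sets out from 16 and comes back at 22. Ph3P=CHCO2Me (toluene, 80 °C) converts 16 into methyl (2E,4R)-4-methyl-6-methylidene-16-phenyl-4-(triethylsilyloxy)hexadec-2-enoate F3. The cobalt conditions of step 13 then give methyl (2E,4R)-4,6-dimethyl-16-phenyl-4-(triethylsilyloxy)-6-(triethylsilylperoxy)hexadec-2-enoate F4. HF·pyridine (THF, 0 °C) removes both silyl groups to give methyl (2E,4R)-6-hydroperoxy-4-hydroxy-4,6-dimethyl-16-phenylhexadec-2-enoate F5, which cannot lactonise. Et2NH in CF3CH2OH effects the 6-exo oxa-Michael closure to methyl 2-[(3R,4R,6S)-4-hydroxy-4,6-dimethyl-6-(10-phenyldecyl)-1,2-dioxan-3-yl]acetate F6, formed beside its C3 and C6 epimers. PPTS in warm toluene lactonises only the isomers with the acetate arm cis to the C4 hydroxyl, and chromatography gives 22.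

## Further compounds

F1 | step 6 | (5R)-5-{2-hydroxy-12-phenyl-2-[(trimethylsilyl)methyl]dodecyl}-2,2,5-trimethyl-1,3-dioxolan-4-one | C[Si](C)(C)CC(O)(CCCCCCCCCCc1ccccc1)C[C@@]2(C)OC(C)(C)OC2=O
F2 | step 13 | (5R)-5-(2-bromo-2-methyl-12-phenyldodecyl)-5-methylfuran-2(5H)-one | CC(Br)(CCCCCCCCCCc1ccccc1)C[C@@]2(C)OC(=O)C=C2
F3 | step 15 | methyl (2E,4R)-4-methyl-6-methylidene-16-phenyl-4-(triethylsilyloxy)hexadec-2-enoate | C=C(CCCCCCCCCCc1ccccc1)C[C@@](/C=C/C(=O)OC)(C)O[Si](CC)(CC)CC
F4 | step 15 | methyl (2E,4R)-4,6-dimethyl-16-phenyl-4-(triethylsilyloxy)-6-(triethylsilylperoxy)hexadec-2-enoate | CC[Si](CC)(CC)OOC(C)(CCCCCCCCCCc1ccccc1)C[C@@](/C=C/C(=O)OC)(C)O[Si](CC)(CC)CC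
F5 | step 15 | methyl (2E,4R)-6-hydroperoxy-4-hydroxy-4,6-dimethyl-16-phenylhexadec-2-enoate | OOC(C)(CCCCCCCCCCc1ccccc1)C[C@@](/C=C/C(=O)OC)(C)O
F6 | step 15 | methyl 2-[(3R,4R,6S)-4-hydroxy-4,6-dimethyl-6-(10-phenyldecyl)-1,2-dioxan-3-yl]acetate | C[C@]1(CCCCCCCCCCc2ccccc2)C[C@@](C)(O)[C@@H](CC(=O)OC)OO1
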